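**Strategy.** Everything rests on closing the carbocycle (C9a, C9, C10, C11, C12, C1; tuberostemonine numbering: pyrrole N4/C9a/C1/C2/C3, azepine N4/C5–C9/C9a, fused lactone O/C11–C14) last, by a formal [3+3] union. Exploited feature: the pyrrole α-carbon C9a next to N4 is a π-nucleophile and C12, on pyrrole C1, can be the γ-carbon of a 2-methoxycarbonylallylboronate, while C9=C10(Et)–C11HO is an enal. One amine-catalysed cascade on a pyrrole carrying this enal on an N4-(CH2)4 tether, the allylboronate on C1 and the finished lactone on C3 makes C9a–C9 (Friedel–Crafts conjugate addition) and C11–C12 (chair allylboration), then lactonises: azepine, carbocycle, α-methylene lactone and four stereocentres. Hydrogenation sets C13.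

Key step: step 7

Remark: the pseudoenantiomer of the cinchona primary amine in step 7 is chosen so that the 9R series is formed, the conditions being the same for either.

**Step 1**
Reactants: 1 1H-pyrrole-3-carbaldehyde; 2 (S)-methylsuccinic anhydride [(3S)-3-methyloxolane-2,5-dione]
Product: 3 (2S)-4-(4-formyl-1H-pyrrol-2-yl)-2-methyl-4-oxobutanoic acid
Conditions: AlCl3 (3.5 equiv), ClCH2CH2Cl/MeNO2, 0 to 23 °C; aq. HCl work-up
Reagents that add atoms: none
Why: Friedel–Crafts acylation with a cyclic anhydride should take place at C5 of the AlCl3-complexed 3-formylpyrrole (the α-position not conjugated with the formyl group) and open the anhydride at its less hindered CH2–C=O carbonyl, so the methyl stereocentre brought in by 2 ends up α to the free acid and is not touched.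

**Step 2**
Reactants: 3 (2S)-4-(4-formyl-1H-pyrrol-2-yl)-2-methyl-4-oxobutanoic acid; 4 6-bromohex-1-ene (2.4 equiv)
Product: 5 hex-5-en-1-yl (2S)-4-[4-formyl-1-(hex-5-en-1-yl)-1H-pyrrol-2-yl]-2-methyl-4-oxobutanoate
Conditions: K2CO3, DMF, 50 °C
Reagents that add atoms: none
Why: SN2 alkylation of the acidic acylpyrrole N–H and of the carboxylate in one pot installs the N-(CH2)4CH=CH2 tether and a throw-away ester, carbonate being too weak a base to epimerise the α-methyl centre.

**Step 3**
Reactants: 5 hex-5-en-1-yl (2S)-4-[4-formyl-1-(hex-5-en-1-yl)-1H-pyrrol-2-yl]-2-methyl-4-oxobutanoate; 6 methyl (triphenylphosphoranylidene)acetate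
Product: 8 hex-5-en-1-yl (2S)-4-[4-[(Z)-2-bromo-3-methoxy-3-oxoprop-1-en-1-yl]-1-(hex-5-en-1-yl)-1H-pyrrol-2-yl]-2-methyl-4-oxobutanoate, via bromo ylide 7 (not isolated)
Conditions: 6, NBS, CH2Cl2, −20 °C; then 5, 23 to 40 °C
Reagents that add atoms: N-bromosuccinimide, O=C1CCC(=O)N1Br
Why: one-pot ylide bromination and Wittig olefination: the stabilised bromo ylide should react only with the aldehyde (the acylpyrrole ketone is a hindered vinylogous amide) and give the (Z)-α-bromoacrylate with the ester trans to the pyrrole.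

**Step 4**
Reactants: 8 the (Z)-α-bromoacrylate; 9 2-(iodomethyl)-4,4,5,5-tetramethyl-1,3,2-dioxaborolane
Product: 11 hex-5-en-1-yl (2S)-4-[1-(hex-5-en-1-yl)-4-[(E)-3-methoxy-3-oxo-2-[(4,4,5,5-tetramethyl-1,3,2-dioxaborolan-2-yl)methyl]prop-1-en-1-yl]-1H-pyrrol-2-yl]-2-methyl-4-oxobutanoate, via zinc reagent 10 (not isolated)
Conditions: 9, Zn dust (Me3SiCl-activated), THF, 23 °C; then 8, Pd(PPh3)4 (5 mol%), THF, 40 °C
Reagents that add atoms: none
Why: Negishi cross-coupling of the borylmethylzinc iodide with the alkenyl bromide proceeds with retention of alkene geometry, so CH2Bpin is placed cis to the pyrrole; ketone, esters and terminal alkenes are inert to the organozinc.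

**Step 5**
Reactants: 11 the allylboronate keto ester
Product: 13 methyl (E)-3-[1-(hex-5-en-1-yl)-5-[(2R,4S)-4-methyl-5-oxooxolan-2-yl]-1H-pyrrol-3-yl]-2-[(4,4,5,5-tetramethyl-1,3,2-dioxaborolan-2-yl)methyl]prop-2-enoate, via hydroxy ester 12 (not isolated)
Conditions: RuCl(p-cymene)[(R,R)-TsDPEN] (2 mol%), HCO2H/Et3N (5:2), EtOAc, 35 °C; then PhMe, 60 °C
Reagents that add atoms: none
Why: Noyori asymmetric transfer hydrogenation of the aryl ketone with the (R,R)-catalyst should give the (R)-carbinol (pyrrole as the large group, as for acetophenone), which lactonises with loss of hex-5-en-1-ol to the trans-(2R,4S) lactone, the 4S methyl centre coming from 2.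

**Step 6**
Reactants: 13 the lactone allylboronate; 14 2-ethylacrolein (2-methylidenebutanal, 5 equiv)
Product: 15 methyl (E)-3-[1-[(E)-6-ethyl-7-oxohept-5-en-1-yl]-5-[(2R,4S)-4-methyl-5-oxooxolan-2-yl]-1H-pyrrol-3-yl]-2-[(4,4,5,5-tetramethyl-1,3,2-dioxaborolan-2-yl)methyl]prop-2-enoate
Conditions: second-generation Hoveyda–Grubbs catalyst (5 mol%), CH2Cl2, 40 °C
Reagents that add atoms: none
Why: olefin cross-metathesis of the terminal alkene with a 1,1-disubstituted enal (as known for methacrolein) should give the (E)-trisubstituted enal, the trisubstituted electron-poor allylboronate alkene being metathesis-inert and too slow to allylate the enal at this temperature.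

**Step 7**
Reactants: 15 the enal allylboronate
Product: 18 (9R,10R,11R,12R,18R,20S)-13-methylidene pentacycle (13,15-didehydro target; cis-fused α-methylene γ-lactone), via azepine aldehyde 16 (not isolated), via borate ester 17 (not isolated)
Conditions: 9-amino-9-deoxy-epi-quinine or 9-amino-9-deoxy-epi-quinidine (20 mol%; the one that gives (9R)-16), CF3CO2H (40 mol%), H2O (5 equiv), PhMe (0.01 M), 23 °C then 50 °C
Reagents that add atoms: none
Why: The primary amine condenses with the α-branched enal to an iminium ion, which pyrrole C9a (the only free α-position, C3 carrying the lactone) attacks in a 7-exo-trig Friedel–Crafts conjugate addition that closes the azepine; enamine protonation and hydrolysis unveil the saturated aldehyde 16, whose C10 centre stays epimerisable through the enamine. The pendant 2-methoxycarbonylallylboronate then adds intramolecularly through a bicyclic chair (Zimmerman–Traxler) transition state (6-exo-trig at the C11 carbonyl, γ-attack by C12), and the borate 17 lactonises by 5-exo-trig acyl substitution with loss of MeOBpin. The closest known reaction types are iminium-catalysed intramolecular pyrrole–enal Friedel–Crafts cyclisations to pyrrolo[1,2-a]azepines and the allylboration–lactonisation of aldehydes with 2-alkoxycarbonylallylboronates. C9 is set by the cinchona amine (face shielding of the iminium ion); C11 and C12 come out cis because the pyrrole, cis to CH2B, sits axial in the chair while the C10 chain is equatorial; C10 is funnelled to the epimer that keeps ethyl equatorial, trans to C8 and cis to O11, since C8, tied back to N4, is pseudo-equatorial at C9. The step needs 1,4- over 1,2-addition (iminium activation), C9a regiochemistry (C3 blocked) and aldehyde-selective allylation (only the saturated aldehyde is within reach of C12).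

**Step 8**
Reactants: 18 the 13-methylidene pentacycle
Product: 19 CNP0232452.1 [(9R,10R,11R,12S,13S,18R,20S)-configured pentacyclic bis-lactone]
Conditions: H2 (1 atm), RhCl(PPh3)3 (10 mol%), benzene/EtOH, 23 °C
Reagents that add atoms: none
Why: homogeneous hydrogenation of the 1,1-disubstituted alkene should deliver hydrogen to the convex face of the cis-fused lactone (the face of H11 and H12), placing the C13 methyl on the concave face (13S), while the pyrrole and the pyrrolylic C–O bond of the C3 lactone, at risk with Pd/C, are left alone.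

**Compound list**
1 | 1H-pyrrole-3-carbaldehyde | O=Cc1cc[nH]c1 | starting material
2 | (S)-methylsuccinic anhydride | O=C1C[C@H](C)C(=O)O1 | starting material
3 | (2S)-4-(4-formyl-1H-pyrrol-2-yl)-2-methyl-4-oxobutanoic acid | O=Cc1c[nH]c(C(=O)C[C@H](C)C(=O)O)c1 | intermediate
4 | 6-bromohex-1-ene | BrCCCCC=C | starting material
5 | hex-5-en-1-yl (2S)-4-[4-formyl-1-(hex-5-en-1-yl)-1H-pyrrol-2-yl]-2-methyl-4-oxobutanoate | O=Cc1cn(CCCCC=C)c(C(=O)C[C@H](C)C(=O)OCCCCC=C)c1 | intermediate
6 | methyl (triphenylphosphoranylidene)acetate | COC(=O)C=P(c1ccccc1)(c1ccccc1)c1ccccc1 | starting material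
7 | methyl bromo(triphenylphosphoranylidene)acetate (bromo ylide, made in the flask) | COC(=O)C(Br)=P(c1ccccc1)(c1ccccc1)c1ccccc1 | intermediate
8 | hex-5-en-1-yl (2S)-4-[4-[(Z)-2-bromo-3-methoxy-3-oxoprop-1-en-1-yl]-1-(hex-5-en-1-yl)-1H-pyrrol-2-yl]-2-methyl-4-oxobutanoate | COC(=O)/C(Br)=C/c1cn(CCCCC=C)c(C(=O)C[C@H](C)C(=O)OCCCCC=C)c1 | intermediate
9 | 2-(iodomethyl)-4,4,5,5-tetramethyl-1,3,2-dioxaborolane | ICB1OC(C)(C)C(C)(C)O1 | starting material
10 | [(4,4,5,5-tetramethyl-1,3,2-dioxaborolan-2-yl)methyl]zinc iodide (zinc reagent, made in the flask) | I[Zn]CB1OC(C)(C)C(C)(C)O1 | intermediate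
11 | hex-5-en-1-yl (2S)-4-[1-(hex-5-en-1-yl)-4-[(E)-3-methoxy-3-oxo-2-[(pinacolboryl)methyl]prop-1-en-1-yl]-1H-pyrrol-2-yl]-2-methyl-4-oxobutanoate | COC(=O)/C(CB1OC(C)(C)C(C)(C)O1)=C/c1cn(CCCCC=C)c(C(=O)C[C@H](C)C(=O)OCCCCC=C)c1 | intermediate
12 | hex-5-en-1-yl (2S,4R)-4-hydroxy-4-[1-(hex-5-en-1-yl)-4-[(E)-3-methoxy-3-oxo-2-[(pinacolboryl)methyl]prop-1-en-1-yl]-1H-pyrrol-2-yl]-2-methylbutanoate | COC(=O)/C(CB1OC(C)(C)C(C)(C)O1)=C/c1cn(CCCCC=C)c([C@H](O)C[C@H](C)C(=O)OCCCCC=C)c1 | intermediate
13 | methyl (E)-3-[1-(hex-5-en-1-yl)-5-[(2R,4S)-4-methyl-5-oxooxolan-2-yl]-1H-pyrrol-3-yl]-2-[(pinacolboryl)methyl]prop-2-enoate | COC(=O)/C(CB1OC(C)(C)C(C)(C)O1)=C/c1cn(CCCCC=C)c([C@H]2C[C@H](C)C(=O)O2)c1 | intermediate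
14 | 2-ethylacrolein (2-methylidenebutanal) | CCC(=C)C=O | starting material
15 | methyl (E)-3-[1-[(E)-6-ethyl-7-oxohept-5-en-1-yl]-5-[(2R,4S)-4-methyl-5-oxooxolan-2-yl]-1H-pyrrol-3-yl]-2-[(pinacolboryl)methyl]prop-2-enoate | COC(=O)/C(CB1OC(C)(C)C(C)(C)O1)=C/c1cn(CCCC/C=C(CC)/C=O)c([C@H]2C[C@H](C)C(=O)O2)c1 | intermediate
16 | methyl (E)-3-[(9R)-3-[(2R,4S)-4-methyl-5-oxooxolan-2-yl]-9-[(2R)-1-oxobutan-2-yl]-6,7,8,9-tetrahydro-5H-pyrrolo[1,2-a]azepin-1-yl]-2-[(pinacolboryl)methyl]prop-2-enoate | CC[C@@H](C=O)[C@H]1CCCCn2c([C@H]3C[C@H](C)C(=O)O3)cc(/C=C(\CB4OC(C)(C)C(C)(C)O4)C(=O)OC)c12 | intermediate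
17 | borate ester of the C11 alcohol: (9R,10R,11R,12R)-tricycle with C11–OBpin cis to C12–C(=CH2)CO2Me, 10-ethyl, C3 lactone | CC[C@H]1[C@@H](OB2OC(C)(C)C(C)(C)O2)[C@@H](C(=C)C(=O)OC)c2cc([C@H]3C[C@H](C)C(=O)O3)n3c2[C@@H]1CCCC3 | intermediate
18 | (9R,10R,11R,12R,18R,20S)-13-methylidene pentacycle (13,15-didehydro target) | CC[C@H]1[C@H]2OC(=O)C(=C)[C@H]2c2cc([C@H]3C[C@H](C)C(=O)O3)n3c2[C@@H]1CCCC3 | intermediate
19 | CNP0232452.1, (9R,10R,11R,12S,13S,18R,20S) | CC[C@H]1[C@H]2OC(=O)[C@@H](C)[C@H]2c2cc([C@H]3C[C@H](C)C(=O)O3)n3c2[C@@H]1CCCC3 | target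

**Step count.** Total: 8 steps. Longest linear sequence: 8 steps (from 1).

**Steps most likely to fail**

Step 7. The ring-closing Friedel–Crafts addition may be slow, because the pyrrole α-carbon is deactivated by the conjugated acrylate and the iminium ion is α-branched. Intermolecular allylboration, allylation of the catalyst-bound aldimine, or cyclisation before C10 has equilibrated (eroding diastereocontrol) could then compete. The fallback decouples the two bond formations with a latent nucleophile: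
- From 8, Negishi coupling with (trimethylsilyl)methylzinc chloride F1 (made in the flask from Me3SiCH2MgCl and ZnCl2; Pd(PPh3)4) would give the (Z)-2-(trimethylsilylmethyl)acrylate keto ester F2.
- Transfer hydrogenation as in step 5 would give the hydroxy ester F3 and, after lactonisation, the lactone F4.
- Cross-metathesis with 14 would give the enal F5.
- The same amine/CF3CO2H catalyst would give the isolable azepine aldehyde F6, the allylsilane being inert to aldehydes without activation.
- Fluoride (Bu4NF, THF, 0 °C) would then trigger the known intramolecular 2-(alkoxycarbonyl)allylsilane–aldehyde cyclisation with lactonisation to the cis-fused α-methylene lactone, rejoining the route at 18.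

Step 5. Hydride transfer to the electron-rich 2-acylpyrrole ketone may be slow, so that conjugate reduction or protodeboronation of the allylboronate, or ionisation of the pyrrolyl carbinol, intervenes. The fallback moves the reduction ahead of the boron chemistry and uses a stoichiometric chiral chloroborane. From 8, (+)-B-chlorodiisopinocampheylborane (THF, −25 °C; diethanolamine work-up) would give the (R)-hydroxy ester F7, which on warming lactonises to the bromoacrylate lactone F8. Negishi coupling of F8 with 10 as in step 4 rejoins the route at 13.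

Step 1. Regiocontrol may be poor in both partners (C2 against C5 of the pyrrole, hindered against unhindered anhydride carbonyl), and conversion of the AlCl3-complexed, deactivated pyrrole may be low. The fallback sets out from 2 and commercial pyrrole. Pyrrol-1-ylmagnesium bromide F9 (from pyrrole and EtMgBr) is C-acylated by 2 to (2S)-2-methyl-4-oxo-4-(1H-pyrrol-2-yl)butanoic acid F10. Rieche formylation (Cl2CHOMe, AlCl3), which 2-acylpyrroles undergo at C4, then gives 3, where the route is rejoined.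

**Further compounds**
F1 | step 7 | (trimethylsilyl)methylzinc chloride | C[Si](C)(C)C[Zn]Cl
F2 | step 7 | hex-5-en-1-yl (2S)-4-[1-(hex-5-en-1-yl)-4-[(Z)-3-methoxy-3-oxo-2-[(trimethylsilyl)methyl]prop-1-en-1-yl]-1H-pyrrol-2-yl]-2-methyl-4-oxobutanoate | COC(=O)/C(C[Si](C)(C)C)=C/c1cn(CCCCC=C)c(C(=O)C[C@H](C)C(=O)OCCCCC=C)c1
F3 | step 7 | hex-5-en-1-yl (2S,4R)-4-hydroxy-4-[1-(hex-5-en-1-yl)-4-[(Z)-3-methoxy-3-oxo-2-[(trimethylsilyl)methyl]prop-1-en-1-yl]-1H-pyrrol-2-yl]-2-methylbutanoate | COC(=O)/C(C[Si](C)(C)C)=C/c1cn(CCCCC=C)c([C@H](O)C[C@H](C)C(=O)OCCCCC=C)c1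
F4 | step 7 | methyl (Z)-3-[1-(hex-5-en-1-yl)-5-[(2R,4S)-4-methyl-5-oxooxolan-2-yl]-1H-pyrrol-3-yl]-2-[(trimethylsilyl)methyl]prop-2-enoate | COC(=O)/C(C[Si](C)(C)C)=C/c1cn(CCCCC=C)c([C@H]2C[C@H](C)C(=O)O2)c1
F5 | step 7 | methyl (Z)-3-[1-[(E)-6-ethyl-7-oxohept-5-en-1-yl]-5-[(2R,4S)-4-methyl-5-oxooxolan-2-yl]-1H-pyrrol-3-yl]-2-[(trimethylsilyl)methyl]prop-2-enoate | COC(=O)/C(C[Si](C)(C)C)=C/c1cn(CCCC/C=C(CC)/C=O)c([C@H]2C[C@H](C)C(=O)O2)c1
F6 | step 7 | methyl (Z)-3-[(9R)-3-[(2R,4S)-4-methyl-5-oxooxolan-2-yl]-9-[(2R)-1-oxobutan-2-yl]-6,7,8,9-tetrahydro-5H-pyrrolo[1,2-a]azepin-1-yl]-2-[(trimethylsilyl)methyl]prop-2-enoate | CC[C@@H](C=O)[C@H]1CCCCn2c([C@H]3C[C@H](C)C(=O)O3)cc(/C=C(\C[Si](C)(C)C)C(=O)OC)c12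
F7 | step 5 | hex-5-en-1-yl (2S,4R)-4-[4-[(Z)-2-bromo-3-methoxy-3-oxoprop-1-en-1-yl]-1-(hex-5-en-1-yl)-1H-pyrrol-2-yl]-4-hydroxy-2-methylbutanoate | COC(=O)/C(Br)=C/c1cn(CCCCC=C)c([C@H](O)C[C@H](C)C(=O)OCCCCC=C)c1
F8 | step 5 | methyl (Z)-2-bromo-3-[1-(hex-5-en-1-yl)-5-[(2R,4S)-4-methyl-5-oxooxolan-2-yl]-1H-pyrrol-3-yl]prop-2-enoate | COC(=O)/C(Br)=C/c1cn(CCCCC=C)c([C@H]2C[C@H](C)C(=O)O2)c1
F9 | step 1 | pyrrol-1-ylmagnesium bromide | Br[Mg]n1cccc1
F10 | step 1 | (2S)-2-methyl-4-oxo-4-(1H-pyrrol-2-yl)butanoic acid | O=C(C[C@H](C)C(=O)O)c1ccc[nH]1
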